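**Late loss.** Late in the grey run, with substrate down to 0.7%, target still falls from 13.5% at 3.00 min to 7.2% at 5.00 min, a loss of 0.314 min⁻¹. In ochre the same loss hides behind late formation. The first reading says 27.4% of spent substrate ends as target, and adding that back to the fall between 5.00 min and 6.00 min gives 0.0849 min⁻¹. This is a rough reading, since it rests on small differences. Between the two temperatures I take the target's loss rate at 70 °C, with second nucleophile as charged, as 0.154 min⁻¹.

**Substrate clock.** Ochre's substrate falls at 0.599 min⁻¹ and amber's, at twice the charge, at 0.627 min⁻¹, so a dilute feed spares little. With grey's 1.63 min⁻¹, target is born on average 1.06 min after substrate meets the heat.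

| flask | substrate | first nucleophile | second nucleophile | temperature | remark | time |
|---|---|---|---|---|---|---|
| ochre | 0.43 M | 0.452 M | 0.86 M | 65 °C | run made earlier |  |
| grey | 0.21 M | 0.452 M | 0.86 M | 76 °C | run made earlier |  |
| amber | 0.86 M | 0.452 M | 0.86 M | 65 °C | run made earlier |  |
| elm | 0.43 M | 0.452 M | 0.860 M | 70 °C | everything together at the start | 6.0 min |
| maple | 0.43 M (fed, over 2.5 min) | 0.452 M | 0.860 M | 70 °C | all else is in the flask from the start; the feed brings no volume worth counting | 6.0 min |
| alder | 0.43 M | 0.452 M (fed, over 2.5 min) | 0.860 M | 70 °C | all else is in the flask from the start; the feed brings no volume worth counting | 6.0 min |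
| ash | 0.43 M | 0.452 M (fed, over 2.5 min) | 0.860 M |  | the addition at 30 °C, then warmed to 70 °C; the feed brings no volume worth counting | 6.0 min |
| birch | 0.43 M (fed, over 40 s) | 0.452 M | 0.860 M | 70 °C | all else is in the flask from the start; the feed brings no volume worth counting | 6.0 min |

| run | time / min | target / % | substrate / % |
|---|---|---|---|
| ochre | 0.417 | 6.1 | 77.7 |
| ochre | 1.33 | 15.8 | 44.5 |
| ochre | 2.00 | 18.0 | 30.1 |
| ochre | 3.00 | 21.0 | 16.0 |
| ochre | 5.00 | 19.7 | 5.0 |
| ochre | 6.00 | 18.7 | 2.7 |
| grey | 0.833 | 18.3 | 25.5 |
| grey | 1.50 | 19.1 | 8.6 |
| grey | 2.50 | 15.6 | 1.5 |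
| grey | 3.00 | 13.5 | 0.7 |
| grey | 4.00 | 9.7 | 0 |
| grey | 5.00 | 7.2 | 0 |
| amber | 0.333 | 5.5 | 81.8 |
| amber | 1.00 | 13.2 | 53.7 |
| amber | 1.50 | 15.9 | 40.4 |
| amber | 2.50 | 20.3 | 21.3 |
| amber | 4.00 | 21.8 | 8.2 |
| amber | 5.00 | 22.1 | 5.1 |

(each reading ± 0.3 percentage points)

* the flask with the highest amount of target, in percent of the substrate charged ("all alike" if they lie within 1.5 percentage points) (elm / maple / alder / ash / birch / all alike)
* final target, as a percentage of the substrate charged, in elm
* final target, as a percentage of the substrate charged, in maple
* final target, as a percentage of the substrate charged, in alder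
* final target, as a percentage of the substrate charged, in ash
* final target, as a percentage of the substrate charged, in birch

- in percentages every species weighs as the substrate in it: one self-condensation product counts as two
- what was read earlier has a scatter of 0.3 percentage points, one standard deviation
- steps that have been proposed: substrate -> intermediate; first nucleophile + intermediate -> target; second nucleophile + intermediate -> other capture product; intermediate -> solvolysis product; second nucleophile + target -> over-reaction product; 2 substrate -> self-condensation product

**My choice.** A target survives its hot wait, the time from that average birth to the end, as exp(−loss rate × wait). That leaves 46.8% in elm, 49.2% in birch, 56.7% in maple and 68.7% in ash, so ash keeps more. Cold, substrate spends about 6.18% of its charge during the feed. I put alder lowest, because its 1.06 min is shorter than the 2.5 min feed, so much intermediate forms before the first nucleophile is in. I charge ash's way and watch for about 3.68% substrate left at the end.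

**The forecast.** It names ash, with elm 14%, maple 16.6%, alder 6.2%, ash 17.6% and birch 14.7%, because “Ash holds the substrate almost unreacted during addition”.

**The flasks.** The highest is ash: elm 13.8%, maple 16.3%, alder 7.83%, ash 18.8%, birch 14.4%.

    substrate → intermediate (k = 0.0160 s⁻¹, Ea = 88.0 kJ mol⁻¹)
    first nucleophile + intermediate → target (k = 0.690 L mol⁻¹ s⁻¹, Ea = 59.0 kJ mol⁻¹)
    second nucleophile + intermediate → other capture product (k = 0.670 L mol⁻¹ s⁻¹, Ea = 64.0 kJ mol⁻¹)
    intermediate → solvolysis product (k = 0.130 s⁻¹, Ea = 79.0 kJ mol⁻¹)
    second nucleophile + target → over-reaction product (k = 0.00440 L mol⁻¹ s⁻¹, Ea = 86.0 kJ mol⁻¹)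
    2 substrate → self-condensation product (k = 1.20 × 10⁻⁵ L mol⁻¹ s⁻¹, Ea = 96.0 kJ mol⁻¹)
    (constants at 70 °C)

**What stands.** In elm, at the amounts charged, the substrate's half-life of 0.72 min is shorter than the 3.1 min of target under over-reaction. At 0.154 min⁻¹, the hot waits leave 68.7% in ash and 56.7% in maple, and at 6.00 min target makes up 65.0% of target plus over-reaction product in ash and 54.6% in maple. In a neighbour of ash with 0.34 M of second nucleophile, 0.154 min⁻¹ scaled in proportion to that charge leaves 86.2%, and of target plus over-reaction product at 6.00 min target makes up 86.4%.

All runs were generated by integration with made-up constants, noise included.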